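## The problem

Compound 26 joins three guaiacyl-type arenes (ring A, ring B, ring C) through two oxygen heterocycles. One is a cis-fused 3,7-dioxabicyclo[3.3.0]octane (furofuran: C1, C2, O3, C4, C5, C6, O7, C8) with ring A on C2 and ring B on C6. The other is a 2,3-dihydrobenzofuran fused to ring B (primed numbers) with ring C on C2' and CH2OH on C3'. Read atom by atom, the stereodescriptors give 1S,2S,5S,6S, so H1/H2 and H5/H6 are cis and both aryl groups lie on the concave (endo) face. They also give 2'S,3'S, so ring C and CH2OH are cis. Both arrangements are the less stable ones, so all six centres must be set kinetically and never allowed to equilibrate.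

The four furofuran centres are contiguous and can relay to one another. C1 fixes C5 through the obligatory cis fusion, the fold of the bicycle decides the face of attack at C6, and C2 can be derived stereospecifically from a neighbour of C1. The two dihydrobenzofuran centres lie beyond the flat ring B, and neither set can control the other. Two independent sources of absolute configuration and a convergent union are therefore required.

All four benzylic C–O bonds stand para to an oxygen donor. Acid ionises them (endo to exo, cis to trans), hydrogenolysis cleaves them, and the free phenols are oxidisable and, as phenoxides, can push out the para-benzylic oxygen. The closing steps must be mild and basic, hydridic or fluoride-based.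

The enabling feature is the array C2–C1–C5. It has the donor ring A at one end and, at the other, a carbon next to C6, which can be held at the carbonyl level and doubled by a removable ester. The O3–C4 unit that bridges the two ends is formaldehyde. The ring C1–C2–O3–C4–C5 is thus the formal (3+2) adduct of a lactone-fused donor–acceptor cyclopropane and CH2O. The geometry of a simple E alkene can be translated, by inversion, into the endo aryl group.

## Retrosynthesis

**Unmasking (26 ⇐ 25 ⇐ 24).** Only O–Si and O–C(=O)N bonds are cut. Fluoride releases the ring C phenol and the primary alcohol (25 → 26), and one step earlier hydride releases the ring A phenol from its diethylcarbamate (24 → 25). Acid-labile and hydrogenolysable groups are excluded by the four donor-activated benzylic ethers. The two kinds of phenol protection are deliberate. Ring C must remain a donor for the C–H insertion, whereas ring A must be a weak donor for the annulation and for the one acidic step. The forward reactions need only be nucleophilic or basic.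

**C6–C5' and C6–H (24 ⇐ 23 ⇐ 11 + 22).**
- The bond between the furofuran and ring B is the only cut that separates the two stereochemical sets. It gives halves of similar size. A cut at C2–ring A would leave all six centres in one piece.
- With C6 as a lactone carbonyl (11), ring B enters as aryllithium 22, made from bromide 21.
- The last centre arises when hydride meets the oxocarbenium ion of lactol 23 on the convex face, which pushes ring B endo.
- The forward steps must give clean mono-addition and a reduction faster than re-ionisation.
- Minor enantiomers of the two halves end up as separable diastereomers of 23 or 24.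

**C5–CO2Me (11 ⇐ 10).** Adding an ester to C5 in the retrosynthetic sense makes C5 doubly activated. This is the retron of a donor–acceptor cyclopropane. The price is one dealkoxycarbonylation, with no stereochemical cost because reprotonation can only restore the cis fusion.

**C2–O3 and C4–C5 (10 ⇐ 8 + 9).**
- Both bonds of the O3–C4 bridge are cut at once. One ring, one quaternary centre and the endo benzylic centre collapse to the bicyclic cyclopropane 8 and formaldehyde 9.
- Cutting only C2–O3 would call for a benzylic cation or quinone methide closure, which favours exo. Cutting only C4–C5 would call for a preformed, labile chloromethyl ether.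
- C4 arrives at its final oxidation level.
- The forward reaction must open the aryl-bearing cyclopropane bond with inversion and must outrun free ionisation. For that reason ring A carries the carbamate.

**Lactone C–O and two cyclopropane bonds (8 ⇐ 7 ⇐ 6 ⇐ 4 + 5).**
- Lactone 8 is the internal ester of hydroxymethyl diester 7, obtained from aldehyde 6.
- Aldehyde 6 is the Michael-initiated ring-closure product of enal 4 and bromomalonate 5 under iminium/enamine catalysis.
- An intramolecular metal-carbenoid addition would make the same ring. However, a carbenoid flanked by two esters is poorly differentiated by chiral ligands, and that route is longer. It is kept only as a fallback.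
- The forward step must deliver the trans aryl/formyl pair in high enantiomeric purity.
- Lactonisation then picks the cis ester by itself.

**Side chain and protection (4 ⇐ 2 + 3; 2 ⇐ 1).** The Cα=Cβ bond is cut to aldehyde 2 and formyl ylide 3, and the carbamate O–C bond is cut to vanillin 1. This is two steps from a bulk chemical. The E geometry is the only demand.

**C2'–C3' (21 ⇐ 20 ⇐ 19 ⇐ 18).**
- Silyl ether 21 and alcohol 20 lead back to the cis ester 19, whose C2'–C3' bond is cut to aryldiazoacetate 18.
- A concerted 1,5 C–H insertion of the rhodium carbenoid favours the cis isomer kinetically and sets both centres catalytically. Cuts at O1'–C2' or C3'–C3a' lead to closures that favour trans or need preset acyclic stereocentres.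
- The precursor is achiral.
- The forward sequence must avoid base until the ester is reduced.

**Assembly of 18 (18 ⇐ 16 + 17; 16 ⇐ 15 + 13; 15 ⇐ 14; 13 ⇐ 12 ⇐ 1).**
- The aryl–C(N2) bond is cut to iodide 16 and ethyl diazoacetate 17. This avoids a multistep homologation to an arylacetate.
- The benzylic ether bond is cut to phenol 15 and alcohol 13.
- Phenol 15 comes from 4-bromoguaiacol 14 by ortho iodination.
- Alcohol 13 comes from vanillin 1 via 12.
- The iodide must react in preference to the bromide, which is reserved for the union.

## Roads not taken

**Alternative 1:**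
- **Cut and key step.** The cut runs through O3–C4 and O7–C8 at the lactone level and leads from the endo,endo bis-lactone A1 to the stereorandom, unsymmetrical dimethyl 2,3-diaroylsuccinate A2. In the forward sense RuCl[(S,S)-TsDPEN](p-cymene) in HCO2H–Et3N would reduce both aryl ketones while C1–H and C5–H equilibrate. Each carbinol would then lactonise on the ester of the neighbouring carbon.
- **Merits.** Four stereocentres and both rings form in one flask, the carbinol centres are catalyst-controlled, and no cryogenic chemistry is needed. In steps to the bicyclic core this road is shorter than the chosen one.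
- **Weak point 1.** A2 is unsymmetrical, so the C1–C5 bond needs a directed coupling of two different aroylacetates, and the valuable ring B/C portion enters at the very start.
- **Weak point 2.** After the first lactonisation the second α-centre is locked into a ring. Its configuration is then dictated by the substrate, and the required endo,endo isomer is the most crowded of the possible outcomes.
- **Weak point 3.** C4 and C8 of A1 are carbonyls. Both must be taken down to CH2 beside benzylic acyloxy bonds para to oxygen donors, either twice through lactol and silane/Lewis acid or by exhaustive reduction and re-etherification. Each option exposes C2 and C6 to ionisation.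
- **Comparison.** The chosen plan offers C4 and C8 at their final oxidation level from the outset, a single adjustable carbon (C6), and one mechanistic reason for each centre.

**Alternative 2:**
- **Cut and key step.** The cut is C3'–C3a', made on the complete furofuran. The bis-silyl ether A3 of the target is traced to the bromoaryl epoxy-ether A4. t-BuLi would exchange the bromine of ring B, and the aryllithium would open the tethered epoxide at its internal carbon (5-exo), which releases the CH2OH oxygen.
- **Merits.** The closure is stereospecific (inversion), so the cis relationship follows from acyclic stereochemistry and not from catalyst selectivity. In that respect it is at least as reliable as a C–H insertion. It is also purely basic, which suits the furofuran.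
- **Weak point 1.** The aryl ether at the donor-activated benzylic centre C2' must be made with defined configuration from a hindered 2,6-disubstituted phenol, where substitution tends toward ionisation.
- **Weak point 2.** The aryllithium can abstract the doubly activated C2'–H through a five-membered transition state and trigger epoxide elimination.
- **Weak point 3.** Attack at the terminal epoxide carbon (6-endo) competes.
- **Weak point 4.** The plan says nothing about the endo,endo furofuran, which it needs in finished form with a free ring B phenol, so the sequence becomes linear.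
- **Comparison.** The chosen plan builds the dihydrobenzofuran early and catalytically from an achiral precursor, on material that is cheap to lose, and it solves the furofuran problem itself.

**Alternative 3:**
- **Cut and key step.** The cut is C1–C2. The endo,endo furofuranone A5 is traced to the α-diazo-γ-butyrolactone A6, which carries ring B on C6 and the ring A benzyloxymethyl arm on C5. With Rh2(OAc)4 the carbenoid at C1 would insert into the benzylic C–H and close the second ring cis-fused.
- **Merits.** This reaction class is well tested for furofuranones and has an intrinsic endo preference, an achiral catalyst suffices, and two centres are relayed from C5. In precedent for the ring-forming event it is stronger than the chosen key step.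
- **Weak point 1.** A6 requires ring B and the C4 arm cis on the lactone, the less stable arrangement beside an ionisable benzylic acyloxy bond.
- **Weak point 2.** Diazo transfer to a plain lactone needs prior α-activation with strong base.
- **Weak point 3.** The ring B/C portion is carried through the whole linear sequence.
- **Weak point 4.** After the insertion the C8 carbonyl must still be removed by lactol formation and silane/Lewis acid, with two strongly donating endo aryl groups in place.
- **Comparison.** The chosen plan is convergent, since the second half enters four steps before the end. C2 has a stereospecific rather than stereoselective origin. The only acidic step meets a ring A that is electronically switched off.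

Key step: step 5

Assumption: the stereodescriptors of the target are taken literally (endo,endo furofuran, 2',3'-cis dihydrobenzofuran), and the sense of induction in steps 3 and 12 is assigned from the accepted shielding models of these catalyst families; should either be reversed, the mirror-image catalyst, equally available, takes its place.

## Route

Step 1
Reactants: 1 vanillin (4-hydroxy-3-methoxybenzaldehyde)
Product: 2 4-formyl-2-methoxyphenyl N,N-diethylcarbamate
Conditions: Et2NCOCl, K2CO3, MeCN, reflux
Reagents that add atoms: diethylcarbamoyl chloride, CCN(CC)C(=O)Cl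
Why: O-Carbamoylation of a phenoxide. The carbamate turns the para oxygen of ring A into a weak donor, as steps 3, 5 and 16 require, and it withstands Lewis acid, hot LiCl and aryllithium at −78 °C.

Step 2
Reactants: 2 4-formyl-2-methoxyphenyl N,N-diethylcarbamate; 3 (triphenylphosphoranylidene)acetaldehyde
Product: 4 2-methoxy-4-[(E)-3-oxoprop-1-enyl]phenyl N,N-diethylcarbamate
Conditions: toluene, 90 °C
Reagents that add atoms: none
Why: Wittig olefination with a stabilised formyl ylide should give the E enal. The acyloxy-substituted benzaldehyde 2 is more electrophilic than the product enal, which limits double homologation.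

Step 3
Reactants: 4 2-methoxy-4-[(E)-3-oxoprop-1-enyl]phenyl N,N-diethylcarbamate; 5 dimethyl bromomalonate
Product: 6 dimethyl (2S,3R)-3-[4-(diethylcarbamoyloxy)-3-methoxyphenyl]-2-formylcyclopropane-1,1-dicarboxylate (aryl and formyl trans)
Conditions: (R)-α,α-diphenylprolinol trimethylsilyl ether (20 mol%), 2,6-lutidine (1.1 equiv), CH2Cl2, 0 °C
Reagents that add atoms: none
Why: Organocatalytic Michael-initiated ring closure (iminium, then enamine catalysis). The diphenyl(silyloxy)methyl group shields one face of the E iminium ion, the malonate carbon adds to the β-carbon on the open face, and the enamine displaces bromide (3-exo-tet) on the same face. Both centres are thereby set and the E geometry becomes the trans aryl/formyl relationship.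

Step 4
Reactants: 6 dimethyl (2S,3R)-3-[4-(diethylcarbamoyloxy)-3-methoxyphenyl]-2-formylcyclopropane-1,1-dicarboxylate
Product: 8 methyl (1R,5S,6R)-6-[4-(diethylcarbamoyloxy)-3-methoxyphenyl]-2-oxo-3-oxabicyclo[3.1.0]hexane-1-carboxylate (exo aryl), via hydroxymethyl diester 7 (not isolated)
Conditions: NaBH4, MeOH, −10 °C; then PPTS (cat.), CH2Cl2, rt
Reagents that add atoms: none
Why: Chemoselective borohydride reduction of the aldehyde followed by lactonisation. Only the ester cis to the new CH2OH can close the five-membered ring, which differentiates the two esters and fixes the quaternary centre without further control.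

Step 5
Reactants: 8 methyl (1R,5S,6R)-6-[4-(diethylcarbamoyloxy)-3-methoxyphenyl]-2-oxo-3-oxabicyclo[3.1.0]hexane-1-carboxylate; 9 formaldehyde (supplied as dry paraformaldehyde)
Product: 10 methyl (1S,2S,5S)-2-[4-(diethylcarbamoyloxy)-3-methoxyphenyl]-6-oxo-3,7-dioxabicyclo[3.3.0]octane-5-carboxylate (endo aryl, cis-fused)
Conditions: Sn(OTf)2 (20 mol%), paraformaldehyde (5 equiv CH2O), 4 Å molecular sieves, CH2Cl2, 0 °C → rt
Reagents that add atoms: none
Why: Divalent tin in Sn(OTf)2 chelates the lactone and ester carbonyls of 8 and polarises the bond between the diacceptor carbon (C1 of the bicyclohexane) and the aryl-bearing carbon (C6), the cyclopropane bond that carries the donor and overlaps best with both carbonyl π systems, so the C1–C5 bond stays intact. The oxygen of monomeric 9, bled from the polymer by the same Lewis acid, attacks the benzylic carbon from the rear of the breaking bond (SN2-like attack on a tight ion pair) and gives an O-alkylated oxocarbenium ion tethered to a tin enolate; after rotation about the former C5–C6 bond the enolate carbon adds to the CH2=O+ carbon. The closest known reaction type is the Lewis-acid-catalysed formal (3+2) cycloaddition of 2-arylcyclopropane-1,1-diesters with aldehydes, which is stereospecific with inversion at the donor carbon and tolerates a further substituent on the third ring carbon. The single ring closed, C1–C2–O3–C4–C5, is completed by the C4–C5 bond in a 5-(enolexo)-endo-trig aldol-type closure, feasible because the acceptor is a freely rotating oxocarbenium ion whose π* orbital can turn toward the enolate. C2 is controlled by the inversion: the exo aryl group of 8, itself the imprint of the E alkene of 4, becomes the endo aryl group of 10. C5 is controlled by the ring: the enolate belongs to the lactone already attached to C1, so the new bond can form only on the face that gives the cis-fused bicyclooctane, leaving the ester on the convex face. The selectivity needed is capture by 9 faster than full ionisation and bond rotation at the benzylic carbon; the weakly donating carbamate, the non-coordinating solvent and the low temperature secure it, and the same carbamate protects ring A from electrophilic hydroxymethylation by activated 9.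

Step 6
Reactants: 10 methyl (1S,2S,5S)-2-[4-(diethylcarbamoyloxy)-3-methoxyphenyl]-6-oxo-3,7-dioxabicyclo[3.3.0]octane-5-carboxylate
Product: 11 (1S,2S,5S)-2-[4-(diethylcarbamoyloxy)-3-methoxyphenyl]-3,7-dioxabicyclo[3.3.0]octan-6-one (endo aryl)
Conditions: LiCl, H2O (2 equiv), DMSO, 135 °C
Reagents that add atoms: none
Why: Krapcho dealkoxycarbonylation. Chloride demethylates the ester, the carboxylate loses CO2 to a lactone enolate, and protonation can only restore the cis fusion, so C5 is S by ring constraint. The C4–O3 bond lies near the nodal plane of that enolate, so β-elimination is not expected, and a dialkylcarbamate survives conditions that would endanger an aryl silyl ether.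

Step 7
Reactants: 1 vanillin
Product: 12 3-methoxy-4-(triisopropylsilyloxy)benzaldehyde
Conditions: TIPSCl, imidazole, DMF, rt
Reagents that add atoms: chlorotriisopropylsilane, CC(C)[Si](Cl)(C(C)C)C(C)C
Why: Standard phenol silylation. The bulky silyl ether keeps ring C a donor for step 12 and resists amine bases, aluminium hydride and organolithium better than a smaller silyl group would.

Step 8
Reactants: 12 3-methoxy-4-(triisopropylsilyloxy)benzaldehyde
Product: 13 [3-methoxy-4-(triisopropylsilyloxy)phenyl]methanol
Conditions: NaBH4, MeOH, 0 °C
Reagents that add atoms: none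
Why: Borohydride reduction of an aromatic aldehyde. No other group is reducible.

Step 9
Reactants: 14 4-bromo-2-methoxyphenol
Product: 15 4-bromo-2-iodo-6-methoxyphenol
Conditions: I2, NaHCO3, THF–H2O, rt
Reagents that add atoms: iodine, II
Why: Electrophilic aromatic iodination through the phenoxide. The para position is blocked by bromine and one ortho position by methoxy, so only C6 is open to the ortho-directing phenoxide.

Step 10
Reactants: 15 4-bromo-2-iodo-6-methoxyphenol; 13 [3-methoxy-4-(triisopropylsilyloxy)phenyl]methanol
Product: 16 5-bromo-1-iodo-3-methoxy-2-{[3-methoxy-4-(triisopropylsilyloxy)phenyl]methoxy}benzene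
Conditions: PPh3, DIAD, THF, 0 °C → rt
Reagents that add atoms: none
Why: Mitsunobu etherification of an acidic phenol with a primary benzylic alcohol. The neutral medium spares the aryl silyl ether and avoids a labile 4-silyloxybenzyl halide.

Step 11
Reactants: 16 5-bromo-1-iodo-3-methoxy-2-{[3-methoxy-4-(triisopropylsilyloxy)phenyl]methoxy}benzene; 17 ethyl diazoacetate
Product: 18 ethyl 2-(5-bromo-3-methoxy-2-{[3-methoxy-4-(triisopropylsilyloxy)phenyl]methoxy}phenyl)-2-diazoacetate
Conditions: Pd(PPh3)4 (5 mol%), Ag2CO3 (0.5 equiv), Et3N, toluene, rt
Reagents that add atoms: none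
Why: Palladium-catalysed cross-coupling of an aryl iodide with the C–H bond of a diazoacetate, with retention of the diazo group. At room temperature zerovalent palladium inserts into C–I and leaves C–Br for step 15.

Step 12
Reactants: 18 ethyl 2-(5-bromo-3-methoxy-2-{[3-methoxy-4-(triisopropylsilyloxy)phenyl]methoxy}phenyl)-2-diazoacetate
Product: 19 ethyl (2S,3R)-5-bromo-7-methoxy-2-[3-methoxy-4-(triisopropylsilyloxy)phenyl]-2,3-dihydro-1-benzofuran-3-carboxylate (2,3-cis)
Conditions: Rh2(R-PTTL)4 (dirhodium tetrakis[N-phthaloyl-(R)-tert-leucinate], 1 mol%), toluene, −60 °C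
Reagents that add atoms: none
Why: Enantioselective intramolecular 1,5 C–H insertion of a donor/acceptor rhodium carbenoid into the ether-activated benzylic CH2. The concerted insertion gives the cis isomer as the kinetic product, and the chiral carboxylate wall selects one of the two enantiotopic hydrogens, so C2' and C3' are set together.

Step 13
Reactants: 19 ethyl (2S,3R)-5-bromo-7-methoxy-2-[3-methoxy-4-(triisopropylsilyloxy)phenyl]-2,3-dihydro-1-benzofuran-3-carboxylate
Product: 20 {(2S,3S)-5-bromo-7-methoxy-2-[3-methoxy-4-(triisopropylsilyloxy)phenyl]-2,3-dihydro-1-benzofuran-3-yl}methanol (2,3-cis)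
Conditions: i-Bu2AlH (2.5 equiv), CH2Cl2, −78 °C; Rochelle salt
Reagents that add atoms: none
Why: Ester reduction with a non-basic aluminium hydride at low temperature avoids enolisation of the cis ester, and excess hydride consumes the epimerisable aldehyde stage at once. The descriptor at C3' changes only because the priorities change.

Step 14
Reactants: 20 {(2S,3S)-5-bromo-7-methoxy-2-[3-methoxy-4-(triisopropylsilyloxy)phenyl]-2,3-dihydro-1-benzofuran-3-yl}methanol
Product: 21 (2S,3S)-5-bromo-3-[(tert-butyldimethylsilyloxy)methyl]-7-methoxy-2-[3-methoxy-4-(triisopropylsilyloxy)phenyl]-2,3-dihydro-1-benzofuran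
Conditions: TBSCl, imidazole, DMF, rt
Reagents that add atoms: tert-butyldimethylsilyl chloride, CC(C)(C)[Si](C)(C)Cl
Why: Silylation of a primary alcohol removes the only acidic proton before metalation. C3' is no longer epimerisable.

Step 15
Reactants: 21 (2S,3S)-5-bromo-3-[(tert-butyldimethylsilyloxy)methyl]-7-methoxy-2-[3-methoxy-4-(triisopropylsilyloxy)phenyl]-2,3-dihydro-1-benzofuran; 11 (1S,2S,5S)-2-[4-(diethylcarbamoyloxy)-3-methoxyphenyl]-3,7-dioxabicyclo[3.3.0]octan-6-one
Product: 23 (1S,2S,5S)-6-hydroxy lactol bearing ring A (carbamate) endo on C2 plus the silylated dihydrobenzofuran-5-yl group on C6 (anomeric mixture), via aryllithium 22 (not isolated)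
Conditions: 21, t-BuLi (2.0 equiv), THF, −78 °C; then 11, −78 °C; AcOH (in THF), −78 °C
Reagents that add atoms: none
Why: Bromine–lithium exchange followed by 1,2-addition of the aryllithium to a γ-lactone. The tetrahedral lithium alkoxide persists at −78 °C, so only one aryl group enters, and the diethylcarbamate is inert to an aryllithium at this temperature. Any competing enolisation merely returns 11, because the fusion can only be cis.

Step 16
Reactants: 23 lactol
Product: 24 (1S,2S,5S,6S)-2-[4-(diethylcarbamoyloxy)-3-methoxyphenyl]-6-{(2S,3S)-3-[(tert-butyldimethylsilyloxy)methyl]-7-methoxy-2-[3-methoxy-4-(triisopropylsilyloxy)phenyl]-2,3-dihydro-1-benzofuran-5-yl}-3,7-dioxabicyclo[3.3.0]octane (endo,endo)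
Conditions: Et3SiH (5 equiv), BF3·OEt2 (1.5 equiv), CH2Cl2, −78 °C; aq. NaHCO3 at −78 °C
Reagents that add atoms: none
Why: Ionic hydrogenation (silane reduction of a cyclic aryl oxocarbenium ion). Hydride enters from the convex face of the folded bicycle, whose concave face is further blocked by ring A, so H6 ends exo and ring B endo (6S). The hemiketal ionises far more easily than any ether at −78 °C, and the carbamate keeps C2–O3 closed.

Step 17
Reactants: 24 fully protected endo,endo furofuran
Product: 25 ring A phenol: 4-[(1S,2S,5S,6S)-6-{(2S,3S)-3-[(tert-butyldimethylsilyloxy)methyl]-7-methoxy-2-[3-methoxy-4-(triisopropylsilyloxy)phenyl]-2,3-dihydro-1-benzofuran-5-yl}-3,7-dioxabicyclo[3.3.0]octan-2-yl]-2-methoxyphenol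
Conditions: LiAlH4, THF, 0 → 40 °C
Reagents that add atoms: none
Why: Reductive cleavage of an aryl carbamate. Hydride adds to the carbamate carbonyl and expels the phenoxide, while ethers, silyl ethers and all six stereocentres are inert to hydride and base.

Step 18
Reactants: 25 ring A phenol
Product: 26 target CNP0303197.1, (1S,2S,5S,6S)-2-(4-hydroxy-3-methoxyphenyl)-6-[(2S,3S)-2-(4-hydroxy-3-methoxyphenyl)-3-(hydroxymethyl)-7-methoxy-2,3-dihydro-1-benzofuran-5-yl]-3,7-dioxabicyclo[3.3.0]octane
Conditions: TBAF, AcOH (1:1), THF, 0 °C
Reagents that add atoms: none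
Why: Fluoride desilylation of the aryl and the primary alkyl silyl ether in one operation. The acetic acid buffer keeps the phenols protonated, so no phenoxide can push out a para-benzylic oxygen, and no acid strong enough to ionise the benzylic ethers is present.

## Compound list

1 | vanillin (4-hydroxy-3-methoxybenzaldehyde) | COc1cc(C=O)ccc1O | starting material
2 | 4-formyl-2-methoxyphenyl N,N-diethylcarbamate | COc1cc(C=O)ccc1OC(=O)N(CC)CC | intermediate
3 | (triphenylphosphoranylidene)acetaldehyde | O=CC=P(c1ccccc1)(c1ccccc1)c1ccccc1 | starting material
4 | 2-methoxy-4-[(E)-3-oxoprop-1-enyl]phenyl N,N-diethylcarbamate | COc1cc(/C=C/C=O)ccc1OC(=O)N(CC)CC | intermediate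
5 | dimethyl bromomalonate | COC(=O)C(Br)C(=O)OC | starting material
6 | dimethyl (2S,3R)-3-[4-(diethylcarbamoyloxy)-3-methoxyphenyl]-2-formylcyclopropane-1,1-dicarboxylate | COc1cc([C@@H]2C(C(=O)OC)(C(=O)OC)[C@H]2C=O)ccc1OC(=O)N(CC)CC | intermediate
7 | dimethyl (2S,3R)-3-[4-(diethylcarbamoyloxy)-3-methoxyphenyl]-2-(hydroxymethyl)cyclopropane-1,1-dicarboxylate (not isolated) | COc1cc([C@@H]2C(C(=O)OC)(C(=O)OC)[C@H]2CO)ccc1OC(=O)N(CC)CC | intermediate
8 | methyl (1R,5S,6R)-6-[4-(diethylcarbamoyloxy)-3-methoxyphenyl]-2-oxo-3-oxabicyclo[3.1.0]hexane-1-carboxylate (exo aryl) | COc1cc([C@@H]2[C@@]3(C(=O)OC)C(=O)OC[C@@H]23)ccc1OC(=O)N(CC)CC | intermediate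
9 | formaldehyde (supplied as paraformaldehyde) | C=O | starting material
10 | methyl (1S,2S,5S)-2-[4-(diethylcarbamoyloxy)-3-methoxyphenyl]-6-oxo-3,7-dioxabicyclo[3.3.0]octane-5-carboxylate (endo aryl) | COc1cc([C@H]2OC[C@]3(C(=O)OC)[C@H]2COC3=O)ccc1OC(=O)N(CC)CC | intermediate
11 | (1S,2S,5S)-2-[4-(diethylcarbamoyloxy)-3-methoxyphenyl]-3,7-dioxabicyclo[3.3.0]octan-6-one (endo aryl) | COc1cc([C@H]2OC[C@@H]3[C@H]2COC3=O)ccc1OC(=O)N(CC)CC | intermediate
12 | 3-methoxy-4-(triisopropylsilyloxy)benzaldehyde | COc1cc(C=O)ccc1O[Si](C(C)C)(C(C)C)C(C)C | intermediate
13 | [3-methoxy-4-(triisopropylsilyloxy)phenyl]methanol | COc1cc(CO)ccc1O[Si](C(C)C)(C(C)C)C(C)C | intermediate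
14 | 4-bromo-2-methoxyphenol | COc1cc(Br)ccc1O | starting material
15 | 4-bromo-2-iodo-6-methoxyphenol | COc1cc(Br)cc(I)c1O | intermediate
16 | 5-bromo-1-iodo-3-methoxy-2-{[3-methoxy-4-(triisopropylsilyloxy)phenyl]methoxy}benzene | COc1cc(Br)cc(I)c1OCc1ccc(O[Si](C(C)C)(C(C)C)C(C)C)c(OC)c1 | intermediate
17 | ethyl diazoacetate | CCOC(=O)C=[N+]=[N-] | starting material
18 | ethyl 2-(5-bromo-3-methoxy-2-{[3-methoxy-4-(triisopropylsilyloxy)phenyl]methoxy}phenyl)-2-diazoacetate | CCOC(=O)C(=[N+]=[N-])c1cc(Br)cc(OC)c1OCc1ccc(O[Si](C(C)C)(C(C)C)C(C)C)c(OC)c1 | intermediate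
19 | ethyl (2S,3R)-5-bromo-7-methoxy-2-[3-methoxy-4-(triisopropylsilyloxy)phenyl]-2,3-dihydro-1-benzofuran-3-carboxylate (cis) | Brc1cc(OC)c2c(c1)[C@@H](C(=O)OCC)[C@@H](c1ccc(O[Si](C(C)C)(C(C)C)C(C)C)c(OC)c1)O2 | intermediate
20 | {(2S,3S)-5-bromo-7-methoxy-2-[3-methoxy-4-(triisopropylsilyloxy)phenyl]-2,3-dihydro-1-benzofuran-3-yl}methanol (cis) | Brc1cc(OC)c2c(c1)[C@@H](CO)[C@@H](c1ccc(O[Si](C(C)C)(C(C)C)C(C)C)c(OC)c1)O2 | intermediate
21 | (2S,3S)-5-bromo-3-[(tert-butyldimethylsilyloxy)methyl]-7-methoxy-2-[3-methoxy-4-(triisopropylsilyloxy)phenyl]-2,3-dihydro-1-benzofuran | Brc1cc(OC)c2c(c1)[C@@H](CO[Si](C)(C)C(C)(C)C)[C@@H](c1ccc(O[Si](C(C)C)(C(C)C)C(C)C)c(OC)c1)O2 | intermediate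
22 | the 5-lithio derivative of 21 (not isolated) | [Li]c1cc(OC)c2c(c1)[C@@H](CO[Si](C)(C)C(C)(C)C)[C@@H](c1ccc(O[Si](C(C)C)(C(C)C)C(C)C)c(OC)c1)O2 | intermediate
23 | (1S,2S,5S)-6-aryl-6-hydroxy-3,7-dioxabicyclo[3.3.0]octane lactol, ring A carbamate endo on C2, anomeric mixture at C6 | COc1cc([C@H]2OC[C@@H]3[C@H]2COC3(O)c2cc(OC)c3c(c2)[C@@H](CO[Si](C)(C)C(C)(C)C)[C@@H](c2ccc(O[Si](C(C)C)(C(C)C)C(C)C)c(OC)c2)O3)ccc1OC(=O)N(CC)CC | intermediate
24 | fully protected (1S,2S,5S,6S,2'S,3'S) endo,endo furofuran (ring A carbamate, ring C triisopropylsilyl ether, primary tert-butyldimethylsilyl ether) | COc1cc([C@H]2OC[C@@H]3[C@H]2CO[C@@H]3c2cc(OC)c3c(c2)[C@@H](CO[Si](C)(C)C(C)(C)C)[C@@H](c2ccc(O[Si](C(C)C)(C(C)C)C(C)C)c(OC)c2)O3)ccc1OC(=O)N(CC)CC | intermediate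
25 | ring A phenol, still silylated on ring C and on the primary alcohol | COc1cc([C@H]2OC[C@@H]3[C@H]2CO[C@@H]3c2cc(OC)c3c(c2)[C@@H](CO[Si](C)(C)C(C)(C)C)[C@@H](c2ccc(O[Si](C(C)C)(C(C)C)C(C)C)c(OC)c2)O3)ccc1O | intermediate
26 | CNP0303197.1 | COc1cc([C@H]2OC[C@@H]3[C@H]2CO[C@@H]3c2cc(OC)c3c(c2)[C@@H](CO)[C@@H](c2ccc(O)c(OC)c2)O3)ccc1O | target

## Step count and least certain steps

Total steps: 18. Longest linear sequence: 11 steps (7, 8, 10, 11, 12, 13, 14, 15, 16, 17, 18, from vanillin 1). Fragment 1 (steps 1–6) and the phenol branch (step 9) run in parallel.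

**Step 5 (key step).**
- **Risk.** Formaldehyde is a weaker oxygen nucleophile than the aryl and alkenyl aldehydes for which this annulation type is established, and the Lewis acid also drives its oligomerisation. The activated cyclopropane may then wait too long. That would allow full ionisation at the benzylic carbon with bond rotation (drift from endo to exo) or internal capture of the cation by the ester carbonyl oxygen.
- **Fallback (from 8, back at 10).** (E)-Cinnamaldehyde, a well-behaved partner of this annulation, takes the place of 9. It should give methyl (1S,2S,5S)-2-[4-(diethylcarbamoyloxy)-3-methoxyphenyl]-6-oxo-4-[(E)-2-phenylethenyl]-3,7-dioxabicyclo[3.3.0]octane-5-carboxylate F1, whose configuration at C4 is of no consequence. Ozonolysis with Me2S work-up cuts the styryl group to the corresponding 4-carbaldehyde F2. Tsuji–Wilkinson decarbonylation with RhCl(PPh3)3 in hot toluene then replaces CHO by H and delivers 10.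

**Step 16.**
- **Risk.** The product is the kinetic isomer, and ring B is a strong para donor. The Lewis acid may re-ionise the new C6–O7 bond (drift to exo) or the C2'–O1' bond (drift of the dihydrobenzofuran from cis to trans) if the temperature rises or the quench is slow. Facial selectivity may also be eroded if the crowded endo approach of ring B raises the convex-face barrier.
- **Fallback (from 23, back at 24, no acid).** Through its ring–chain equilibrium, 23 is reduced under catalyst control by Corey–Bakshi–Shibata reduction with the Me-oxazaborolidine (enantiomer chosen for the S carbinol) and BH3·SMe2. The product is the all-cis 2,3,4-trisubstituted tetrahydrofuran diol with an (S)-configured CH(OH)–ring B group, F3. Selective mesylation of the primary hydroxyl (MsCl, 2,4,6-collidine, −20 °C) gives the primary monomesylate F4. NaH in THF then closes O7–C8 by a 5-exo-tet Williamson reaction, which leaves the benzylic configuration untouched and gives 24.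

**Step 12.**
- **Risk.** The 7'-methoxy group buttresses the benzyloxy group, and the ester is ethyl rather than methyl. Discrimination between the two enantiotopic hydrogens may therefore be incomplete, and oxonium ylide formation with benzyl migration may compete.
- **Fallback (from scalemic 20, back at enantiopure 20).** This replaces catalyst control by resolution. Steglich esterification with (S)-2-methoxy-2-phenylacetic acid (DCC, DMAP) gives the (S)-O-methylmandelate ester of 20, F5. Its diastereomers are separated by chromatography or crystallisation, and i-Bu2AlH at −78 °C releases 20 without any basic step.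

**Step 11.**
- **Risk.** The iodide is electron-rich and flanked by a bulky benzyloxy group, so oxidative addition and the coupling may be slow. Palladium-induced loss of nitrogen from 17 or 18, with carbene dimerisation, may then take over.
- **Fallback (from 16, back at 18).** Reformatsky–Negishi coupling of 16 with BrZnCH2CO2Et (Pd2(dba)3, XPhos, THF, rt, C–I selective) gives ethyl 2-(5-bromo-3-methoxy-2-{[3-methoxy-4-(triisopropylsilyloxy)phenyl]methoxy}phenyl)acetate F6. Regitz diazo transfer with 4-acetamidobenzenesulfonyl azide and DBU in MeCN converts it into 18.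

**Step 3.**
- **Risk.** The amine catalyst may re-activate the formyl group of the product as an iminium ion and open the donor–acceptor cyclopropane, with loss of stereochemical integrity. Slow conjugate addition may also leave room for an uncatalysed background reaction.
- **Fallback (from 4, back at 8, carbenoid chemistry).** Luche reduction (NaBH4, CeCl3·7H2O) gives 4-[(E)-3-hydroxyprop-1-enyl]-2-methoxyphenyl N,N-diethylcarbamate F7. Acylation with methyl 3-chloro-3-oxopropanoate and pyridine gives the mixed methyl cinnamyl malonate F8. Regitz diazo transfer gives the diazomalonate F9. Intramolecular cyclopropanation with CuOTf and the tert-butyl bis(oxazoline) ligand of the appropriate handedness closes 8 with the same exo aryl geometry. Because enantioselection by such diester carbenoids is expected to be modest, 8 would have to be enriched by recrystallisation.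

## Further compounds

F1 | step 5 | methyl (1S,2S,5S)-2-[4-(diethylcarbamoyloxy)-3-methoxyphenyl]-6-oxo-4-[(E)-2-phenylethenyl]-3,7-dioxabicyclo[3.3.0]octane-5-carboxylate (C4 undefined) | COc1cc([C@H]2OC(/C=C/c3ccccc3)[C@]3(C(=O)OC)[C@H]2COC3=O)ccc1OC(=O)N(CC)CC
F2 | step 5 | methyl (1S,2S,5S)-2-[4-(diethylcarbamoyloxy)-3-methoxyphenyl]-4-formyl-6-oxo-3,7-dioxabicyclo[3.3.0]octane-5-carboxylate (C4 undefined) | COc1cc([C@H]2OC(C=O)[C@]3(C(=O)OC)[C@H]2COC3=O)ccc1OC(=O)N(CC)CC
F3 | step 16 | all-cis tetrahydrofuran diol: ring A carbamate on C2, CH2OH on C3, (S)-CH(OH)–ring B on C4 | COc1cc([C@H]2OC[C@@H]([C@H](O)c3cc(OC)c4c(c3)[C@@H](CO[Si](C)(C)C(C)(C)C)[C@@H](c3ccc(O[Si](C(C)C)(C(C)C)C(C)C)c(OC)c3)O4)[C@H]2CO)ccc1OC(=O)N(CC)CC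
F4 | step 16 | primary monomesylate of F3 | COc1cc([C@H]2OC[C@@H]([C@H](O)c3cc(OC)c4c(c3)[C@@H](CO[Si](C)(C)C(C)(C)C)[C@@H](c3ccc(O[Si](C(C)C)(C(C)C)C(C)C)c(OC)c3)O4)[C@H]2COS(C)(=O)=O)ccc1OC(=O)N(CC)CC
F5 | step 12 | (S)-2-methoxy-2-phenylacetate ester of 20 | Brc1cc(OC)c2c(c1)[C@@H](COC(=O)[C@@H](OC)c1ccccc1)[C@@H](c1ccc(O[Si](C(C)C)(C(C)C)C(C)C)c(OC)c1)O2
F6 | step 11 | ethyl 2-(5-bromo-3-methoxy-2-{[3-methoxy-4-(triisopropylsilyloxy)phenyl]methoxy}phenyl)acetate | CCOC(=O)Cc1cc(Br)cc(OC)c1OCc1ccc(O[Si](C(C)C)(C(C)C)C(C)C)c(OC)c1
F7 | step 3 | 4-[(E)-3-hydroxyprop-1-enyl]-2-methoxyphenyl N,N-diethylcarbamate | COc1cc(/C=C/CO)ccc1OC(=O)N(CC)CC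
F8 | step 3 | methyl (E)-3-[4-(diethylcarbamoyloxy)-3-methoxyphenyl]prop-2-enyl malonate | COC(=O)CC(=O)OC/C=C/c1ccc(OC(=O)N(CC)CC)c(OC)c1
F9 | step 3 | methyl (E)-3-[4-(diethylcarbamoyloxy)-3-methoxyphenyl]prop-2-enyl 2-diazomalonate | COC(=O)C(=[N+]=[N-])C(=O)OC/C=C/c1ccc(OC(=O)N(CC)CC)c(OC)c1
A1 | alternative 1 | endo,endo-2,6-diaryl-3,7-dioxabicyclo[3.3.0]octane-4,8-dione, tris(tert-butyldimethylsilyl) ether | COc1cc([C@H]2OC(=O)[C@@H]3[C@H]2C(=O)O[C@@H]3c2cc(OC)c3c(c2)[C@@H](CO[Si](C)(C)C(C)(C)C)[C@@H](c2ccc(O[Si](C)(C)C(C)(C)C)c(OC)c2)O3)ccc1O[Si](C)(C)C(C)(C)C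
A2 | alternative 1 | dimethyl 2,3-diaroylsuccinate (C1 and C5 stereorandom) | COC(=O)C(C(=O)c1ccc(O[Si](C)(C)C(C)(C)C)c(OC)c1)C(C(=O)OC)C(=O)c1cc(OC)c2c(c1)[C@@H](CO[Si](C)(C)C(C)(C)C)[C@@H](c1ccc(O[Si](C)(C)C(C)(C)C)c(OC)c1)O2
A3 | alternative 2 | bis(tert-butyldimethylsilyl) ether of the target (both phenols silylated) | COc1cc([C@H]2OC[C@@H]3[C@H]2CO[C@@H]3c2cc(OC)c3c(c2)[C@@H](CO)[C@@H](c2ccc(O[Si](C)(C)C(C)(C)C)c(OC)c2)O3)ccc1O[Si](C)(C)C(C)(C)C
A4 | alternative 2 | endo,endo furofuran whose ring B carries bromine and the 1-aryl-2,3-epoxypropyl ether | COc1cc([C@H]2OC[C@@H]3[C@H]2CO[C@@H]3c2cc(OC)c(O[C@H](c3ccc(O[Si](C)(C)C(C)(C)C)c(OC)c3)[C@H]3CO3)c(Br)c2)ccc1O[Si](C)(C)C(C)(C)C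
A5 | alternative 3 | endo,endo-2,6-diaryl-3,7-dioxabicyclo[3.3.0]octan-8-one, tris(tert-butyldimethylsilyl) ether | COc1cc([C@H]2OC[C@@H]3[C@H]2C(=O)O[C@@H]3c2cc(OC)c3c(c2)[C@@H](CO[Si](C)(C)C(C)(C)C)[C@@H](c2ccc(O[Si](C)(C)C(C)(C)C)c(OC)c2)O3)ccc1O[Si](C)(C)C(C)(C)C
A6 | alternative 3 | cis-4,5-disubstituted 3-diazo-γ-butyrolactone with ring B on C6 and the ring A benzyloxymethyl arm on C5 | COc1cc(COC[C@@H]2C(=[N+]=[N-])C(=O)O[C@@H]2c2cc(OC)c3c(c2)[C@@H](CO[Si](C)(C)C(C)(C)C)[C@@H](c2ccc(O[Si](C)(C)C(C)(C)C)c(OC)c2)O3)ccc1O[Si](C)(C)C(C)(C)C
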